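In a one-step world, substrate turns to target and stays there, and waiting costs nothing; this flask has a step that eats target and a solid that shelters it.

    gas phase ⇌ dissolved gas, rate k1*(csat - [dissolved gas]) (k1 = 4.80 s⁻¹, csat = 0.34 mM)
    substrate + dissolved gas + catalyst → catalyst + target (k2 = 4.60 × 10⁷ M⁻² s⁻¹)
    target → over-reaction product (k3 = 0.00382 s⁻¹)
    crystals ⇌ target, rate k4*(cs4 - [target]) while solid is left; crystals form when [target] > cs4 (cs4 = 0.044 mM, k4 = 4.79 s⁻¹)

substrate 0.0020 M; gas phase 0.34 mM (held); catalyst 0.2 mol%; time 8.0 min

- what is said of target includes crystals
- crystals is a solid; its amount is given per volume of the solution
- at the start none of the gas is dissolved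
- run time (flask): 8.0 min

* how much target and crystals together there is at 8.0 min, in percent of the substrate charged
* the change that raises the amount of target and crystals together at 8.0 min, in percent of the substrate charged most ("none" if none brings more than 2 percentage points) (maple / cedar / birch / elm / none)
* amount of target and crystals together at 8.0 min, in percent of the substrate charged, after birch

- maple: doubling the saturation concentration of gas phase, all else as stated
- cedar: doubling the transfer coefficient of step 1, all else as stated
- birch: doubling the amount of catalyst, all else as stated
- elm: doubling the dissolution coefficient of step 4, all else as stated

Does the gas keep up? The crossing has a half-life of 0.144 s, faster than the 1.9 s in which step 2 alone halves the dissolved gas at the charged concentrations. So I hold [dissolved gas] near 0.34 mM, and the substrate falls pseudo-first-order with a half-life of 11.1 s.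

Does the target form before step 3 can touch it? Step 3 alone halves dissolved target in 3.0 min, far longer than that half-life, and the charge of 0.0020 M stands far above the solubility of 0.044 mM. So I expect crystals, with [target] held near the solubility.

What, then, does step 3 take? I reckon 0.00504 min⁻¹: this is the leak, the share of the charge that step 3 takes per minute while crystals stand. Over 8.0 min it costs 4.03%, so I commit to 96.0%. The leak holds k3, cs4 and the charge, and maple, cedar, birch and elm move none of these, so I say none, with birch unchanged.

The forecast gives 95.9% against my 96.0%, then none, and 95.9% after birch, in the words “that loss depends on the solubility cap and the run time rather than on how fast the target forms”.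

The simulation gives 95.9%, none, and 95.9% after birch; elm brings 0.037 percentage points. In the neighbour flask, with 5.0 × 10⁻⁴ M of substrate at the same loading and time, the leak becomes 0.0202 min⁻¹, which reckons to 16.2% by 8.0 min, and the neighbour flask holds 16.1% of over-reaction product then. The flask itself has not come to rest: by 80.0 min its target and crystals together fall to 59.6%, a further drop of 36 points. The leak reckons 40.3% lost by then, and the flask holds 40.4% of over-reaction product, with crystals still at 57.4%.

The constants used here are assumed; the rest is arithmetic.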